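The route rests on disconnecting ring C of the flavone at the O1–C2 bond, with the C3 methoxy group traced back to a C3 iodide. The feature exploited is that the oxygen on C8a, carried as the methoxy group ortho to the ketone of a 2,3,4-trimethoxyphenyl ynone, sits within reach of C2 of a C2≡C3 alkyne. In one operation, iodine monochloride closes ring C by 6-endo-dig attack of that oxygen, removes its methyl group and leaves iodine at C3 as the handle for the third methoxy group. The precursor is the diaryl ynone joining the 2,3,4-trimethoxybenzoyl unit to the 3-benzyloxy-4-methoxyphenyl alkyne.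

Key step: step 4

Remark: the target has no stereocentre, so no step sets or preserves configuration. The atom mapping of the key step was checked against the target: the 2-, 3- and 4-methoxy groups of the ketone ring of ynone 7 become O1, the C8 methoxy group and the C7 methoxy group of 8. The benzyl ether on the ring B hydroxyl is kept because it should tolerate ICl and the copper step and is removed last under neutral conditions.

**Step 1**
Reactants: 1 isovanillin (3-hydroxy-4-methoxybenzaldehyde); 2 benzyl bromide
Product: 3 3-benzyloxy-4-methoxybenzaldehyde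
Conditions: BnBr (1.1 equiv), K2CO3, DMF, rt
Reagents that add atoms: benzyl bromide (compound 2), BrCc1ccccc1
Why: Williamson ether synthesis, in which the phenoxide formed by K2CO3 displaces bromide from the benzylic carbon by SN2 while the non-enolisable aldehyde is untouched.

**Step 2**
Reactants: 3 3-benzyloxy-4-methoxybenzaldehyde
Product: 4 2-benzyloxy-4-ethynyl-1-methoxybenzene
Conditions: dimethyl (1-diazo-2-oxopropyl)phosphonate (1.3 equiv), K2CO3 (2 equiv), MeOH, 0 °C to rt
Reagents that add atoms: dimethyl (1-diazo-2-oxopropyl)phosphonate (Ohira–Bestmann reagent), CC(=O)C(=[N+]=[N-])P(=O)(OC)OC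
Why: Ohira–Bestmann variant of the Seyferth–Gilbert homologation, in which methanolysis of the reagent gives the diazomethylphosphonate anion that adds to the aryl aldehyde, and Horner–Wadsworth–Emmons-type elimination, loss of N2 and a 1,2-shift in the alkylidene carbene give the terminal alkyne under mild base that the benzyl ether tolerates.

**Step 3**
Reactants: 5 2,3,4-trimethoxybenzoic acid; 4 2-benzyloxy-4-ethynyl-1-methoxybenzene
Product: 7 3-(3-benzyloxy-4-methoxyphenyl)-1-(2,3,4-trimethoxyphenyl)prop-2-yn-1-one, via 2,3,4-trimethoxybenzoyl chloride 6 (not isolated)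
Conditions: (COCl)2, cat. DMF, CH2Cl2, 0 °C to rt, evaporate; then 4, PdCl2(PPh3)2 (2 mol%), CuI (4 mol%), Et3N, THF, rt, argon
Reagents that add atoms: none
Why: Acyl Sonogashira coupling, in which the acid chloride made with oxalyl chloride and catalytic DMF adds oxidatively to zerovalent palladium (formed from PdCl2(PPh3)2), the copper acetylide generated by CuI and Et3N transmetalates, and reductive elimination forms the ynone C–C bond at room temperature.

**Step 4**
Reactants: 7 3-(3-benzyloxy-4-methoxyphenyl)-1-(2,3,4-trimethoxyphenyl)prop-2-yn-1-one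
Product: 8 2-(3-benzyloxy-4-methoxyphenyl)-3-iodo-7,8-dimethoxy-4H-chromen-4-one
Conditions: ICl (1.2 equiv, 1 M in CH2Cl2), CH2Cl2, −78 °C; then aq. Na2S2O3
Reagents that add atoms: iodine monochloride, ClI
Why: ICl delivers electrophilic iodine to the C2≡C3 alkyne, the oxygen of the methoxy group ortho to the ketone attacks anti to iodine at the aryl-bearing alkyne carbon to give a cyclic methyloxonium ion, and chloride then removes the methyl group by SN2 attack as chloromethane, which makes the closure irreversible. The closest known reaction type is the iodine monochloride-induced iodocyclisation of 2-methoxyaryl alkynones to 3-iodochromones. Ring C is closed in the 6-endo-dig mode, forming O1–C2 and C3–I in one operation; no stereocentre is created. The step needs 6-endo closure in preference to 5-exo closure to an aurone-type product, and this is secured by the polarisation of the ynone, whose carbonyl-remote carbon is the electrophilic terminus and is further stabilised as a cation by the para-methoxy donor of ring B. It also needs the right oxygen to react, and only the methoxy group on the future C8a can reach that carbon through a six-membered transition state, the 3- and 4-methoxy groups being too far away. Alkyne activation should outrun iodination of the alkoxyarenes at −78 °C with only a small excess of ICl, since both rings are deactivated by conjugation with the ynone.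

**Step 5**
Reactants: 8 2-(3-benzyloxy-4-methoxyphenyl)-3-iodo-7,8-dimethoxy-4H-chromen-4-one
Product: 9 2-(3-benzyloxy-4-methoxyphenyl)-3,7,8-trimethoxy-4H-chromen-4-one
Conditions: CuI (20 mol%), 1,10-phenanthroline (40 mol%), Cs2CO3 (2 equiv), MeOH–toluene, 110 °C, sealed tube
Reagents that add atoms: methanol, CO
Why: Ullmann-type C–O coupling, in which the phenanthroline-ligated methoxide complex of monovalent copper should activate the electron-poor C3–I bond of the vinylogous ester and release the enol ether by reductive elimination, a known reaction type for aryl and vinyl iodides with aliphatic alcohols, while the 2-aryl group disfavours conjugate attack of methoxide at C2.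

**Step 6**
Reactants: 9 2-(3-benzyloxy-4-methoxyphenyl)-3,7,8-trimethoxy-4H-chromen-4-one
Product: 10 diplotrin B, 2-(3-hydroxy-4-methoxyphenyl)-3,7,8-trimethoxy-4H-chromen-4-one
Conditions: H2 (1 atm), 10% Pd/C, EtOAc–MeOH, rt
Reagents that add atoms: none
Why: Catalytic hydrogenolysis of the benzyl aryl ether cleaves the benzylic C–O bond, while the tetrasubstituted C2=C3 bond of the vinylogous ester, the aryl methyl ethers and the C3 enol ether should not be reduced under these mild conditions.

**Compound list**
1 | isovanillin (3-hydroxy-4-methoxybenzaldehyde) | COc1ccc(C=O)cc1O | starting material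
2 | benzyl bromide | BrCc1ccccc1 | starting material
3 | 3-benzyloxy-4-methoxybenzaldehyde | COc1ccc(C=O)cc1OCc1ccccc1 | intermediate
4 | 2-benzyloxy-4-ethynyl-1-methoxybenzene | COc1ccc(C#C)cc1OCc1ccccc1 | intermediate
5 | 2,3,4-trimethoxybenzoic acid | COc1ccc(C(=O)O)c(OC)c1OC | starting material
6 | 2,3,4-trimethoxybenzoyl chloride (formed in the flask, not isolated) | COc1ccc(C(Cl)=O)c(OC)c1OC | intermediate
7 | 3-(3-benzyloxy-4-methoxyphenyl)-1-(2,3,4-trimethoxyphenyl)prop-2-yn-1-one | COc1ccc(C(=O)C#Cc2ccc(OC)c(OCc3ccccc3)c2)c(OC)c1OC | intermediate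
8 | 2-(3-benzyloxy-4-methoxyphenyl)-3-iodo-7,8-dimethoxy-4H-chromen-4-one | COc1ccc(-c2oc3c(OC)c(OC)ccc3c(=O)c2I)cc1OCc1ccccc1 | intermediate
9 | 2-(3-benzyloxy-4-methoxyphenyl)-3,7,8-trimethoxy-4H-chromen-4-one | COc1ccc(-c2oc3c(OC)c(OC)ccc3c(=O)c2OC)cc1OCc1ccccc1 | intermediate
10 | diplotrin B, 2-(3-hydroxy-4-methoxyphenyl)-3,7,8-trimethoxy-4H-chromen-4-one | COc1ccc(-c2oc3c(OC)c(OC)ccc3c(=O)c2OC)cc1O | target

**Step count and risk**
Total step count: 6. Longest linear sequence: 6 steps (isovanillin 1 to diplotrin B 10; acid 5 enters at step 3).

Steps most likely to fail: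

1. Step 4 (iodocyclisation). Electrophilic iodination of the alkoxy-substituted arenes, or closure in the 5-exo sense, may compete with the wanted 6-endo closure. The fallback builds ring C without alkyne activation. It sets out from aldehyde 3. Claisen–Schmidt condensation with purchasable 1-(2-hydroxy-3,4-dimethoxyphenyl)ethanone (KOH, EtOH, rt) should give (E)-3-(3-benzyloxy-4-methoxyphenyl)-1-(2-hydroxy-3,4-dimethoxyphenyl)prop-2-en-1-one F2. Oxidative cyclisation with catalytic I2 in DMSO at 130 °C should give 2-(3-benzyloxy-4-methoxyphenyl)-7,8-dimethoxy-4H-chromen-4-one F3. Iodination at C3 with I2 and (NH4)2Ce(NO3)6 in MeCN (alternatively LDA, THF, −78 °C, then I2) comes back to the route at compound 8.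

2. Step 5 (copper-catalysed methoxylation). Reductive loss of iodine, or addition of methoxide at C2 with opening of the pyranone ring, may outpace the C–O coupling. The fallback introduces the oxygen through boron and sets out from compound 8. Miyaura borylation (B2pin2, PdCl2(dppf), KOAc, dioxane, 80 °C) should give 2-(3-benzyloxy-4-methoxyphenyl)-7,8-dimethoxy-3-(4,4,5,5-tetramethyl-1,3,2-dioxaborolan-2-yl)-4H-chromen-4-one F4. Oxidation (NaBO3·4H2O, THF–H2O, rt) should give 2-(3-benzyloxy-4-methoxyphenyl)-3-hydroxy-7,8-dimethoxy-4H-chromen-4-one F5. O-Methylation (MeI, K2CO3, acetone, reflux) comes back to the route at compound 9.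

3. Step 3 (acyl Sonogashira coupling). Slow oxidative addition of the ortho-substituted, electron-rich aroyl chloride may let oxidative dimerisation of the alkyne and amine addition to the ynone take over. The fallback forms the same C–C bond by carbonyl addition and sets out from alkyne 4. Deprotonation with n-BuLi (THF, −78 °C) and addition to purchasable 2,3,4-trimethoxybenzaldehyde should give racemic 3-(3-benzyloxy-4-methoxyphenyl)-1-(2,3,4-trimethoxyphenyl)prop-2-yn-1-ol F1. Oxidation with MnO2 (CH2Cl2, rt) comes back to the route at compound 7.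

**Further compounds**
F1 | step 3 | 3-(3-benzyloxy-4-methoxyphenyl)-1-(2,3,4-trimethoxyphenyl)prop-2-yn-1-ol (racemic) | COc1ccc(C(O)C#Cc2ccc(OC)c(OCc3ccccc3)c2)c(OC)c1OC
F2 | step 4 | (E)-3-(3-benzyloxy-4-methoxyphenyl)-1-(2-hydroxy-3,4-dimethoxyphenyl)prop-2-en-1-one | COc1ccc(/C=C/C(=O)c2ccc(OC)c(OC)c2O)cc1OCc1ccccc1
F3 | step 4 | 2-(3-benzyloxy-4-methoxyphenyl)-7,8-dimethoxy-4H-chromen-4-one | COc1ccc(-c2cc(=O)c3ccc(OC)c(OC)c3o2)cc1OCc1ccccc1
F4 | step 5 | 2-(3-benzyloxy-4-methoxyphenyl)-7,8-dimethoxy-3-(4,4,5,5-tetramethyl-1,3,2-dioxaborolan-2-yl)-4H-chromen-4-one | COc1ccc(-c2oc3c(OC)c(OC)ccc3c(=O)c2B4OC(C)(C)C(C)(C)O4)cc1OCc1ccccc1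
F5 | step 5 | 2-(3-benzyloxy-4-methoxyphenyl)-3-hydroxy-7,8-dimethoxy-4H-chromen-4-one | COc1ccc(-c2oc3c(OC)c(OC)ccc3c(=O)c2O)cc1OCc1ccccc1
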